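Take a small charge of substrate under held gas and ask how much target a long run leaves.

all flasks: gas 22 mM (held)

| run | substrate | remark | time |
|---|---|---|---|
| ochre | 0.36 M | run made earlier |  |
| maple | 0.18 M |  | 2.5 d |
| alder | 0.18 M |  | 4.0 d |

- ochre (time / h: target / %, substrate / %): 3.00: 0, 94.1; 6.00: 2.3, 87.7; 10.0: 4.9, 78.8; 12.0: 6.3, 75.0

(each reading ± 0.5 percentage points)

- at the start none of the gas is in solution

- which of the two there is more of at the end, maple (isomer of the product / target)
- which of the two there is more of at the end, alder (isomer of the product / target)
- target at the end, in percent of the substrate charged, maple
- target at the end, in percent of the substrate charged, alder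

Read the substrate column of the ochre run first. Its last row, 75.0% left at 12.0 h, reads as a first-order time constant of 41.7 h. The first row reads longer, 49.3 h, so treat this clock as rough.

Now set the columns against each other. From 6.00 h to 12.0 h in ochre, substrate falls by 13 percentage points and target climbs by 4 points, so the target gained reads as 31.5% of the substrate lost. Call this target gained per substrate lost the yield share, the instantaneous yield. Split the span at the third row: ochre gives 29.2%, then 36.8%, and with a scatter of 0.5 points per reading I do not read these two as different. So freeze the share.

My own reckoning takes percentages as independent of the charge and multiplies the share by the substrate lost on that clock. It gives 24.0% target for maple and 28.3% for alder. The isomer is unread in ochre, so I put no figure on it.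

The forecast differs: it names target for maple and target for alder, at 52% and 70%, higher than mine, holding “it more likely that the isomer is an intermediate”.

Maple ends with 25.1% target against 16.3% isomer. Alder ends with 18.5% target against 25.3% isomer.

    substrate ⇌ intermediate A (K = 7.71, k = 1.43 × 10⁻⁴ /min)
    substrate + coupling partner → intermediate B (k = 0.0204 /M/min)
    intermediate B ⇌ intermediate C (K = 11.0, k = 1.92 × 10⁻⁴ /min)
    coupling partner + intermediate B → target (k = 0.157 /M/min)
    target ⇌ isomer of the product (K = 2.90, k = 2.85 × 10⁻⁴ /min)
    target → over-reaction product (k = 1.74 × 10⁻⁴ /min)
    gas ⇌ coupling partner, rate k7*(csat - [coupling partner]) (kL = 0.0132 /min)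

Maple stands 1.1 points above my reckoning with the frozen share, but alder stands 9.8 points below that reckoning, alder's target going from 25.8% at 2.00 d to 18.5% at 4.00 d. Read the same flask as alder later, at 6.0 d: the same share and clock give 30.5%, and that flask holds 11.6% target.

(All runs come from a simulation for an exercise; the scatter is artificial.)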